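- At 3.0 d the summer flask is to be read, and one option may then be taken; the problem stands as follows.

| setting | summer | dawn | flask |
|---|---|---|---|
| starting material | 0.010 M | 0.010 M | 0.010 M |
| partner | 0.80 equiv | 0.80 equiv | 0.800 equiv |
| gas | 4.6 mM (held) | 4.6 mM (held) | 4.6 mM (held) |
| temperature | 100 °C | 85 °C | 100 °C |
| remark | the very flask that is asked about, followed so far | run made earlier |  |
| time |  |  | 3.0 d |

| run | time / h | target / % | starting material / % |
|---|---|---|---|
| summer | 8.00 | 20.4 | 40.9 |
| summer | 15.0 | 38.3 | 24.9 |
| summer | 20.0 | 44.9 | 17.8 |
| summer | 30.0 | 46.8 | 8.7 |
| summer | 40.0 | 40.6 | 3.1 |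
| dawn | 15.0 | 21.5 | 48.7 |
| dawn | 30.0 | 41.6 | 27.9 |
| dawn | 40.0 | 46.8 | 18.5 |
| dawn | 60.0 | 47.6 | 6.6 |
| dawn | 96.0 | 42.0 | 1.2 |

(standard deviation of a reading: 0.5 percentage points)

- target that was removed still counts
- at the start none of the gas is in solution
- additions bring no volume worth counting

- north-west: at 3.0 d raise the temperature by 25 K, then wait 40 h
- north-east: at 3.0 d take out 90% of the target then present, then wait 40 h
- south: at 3.0 d add partner, 50.0% of the amount charged, then wait 40 h
- east: change nothing and wait 40 h more

* target, in percent of the starting material first charged, at 3.0 d
* the option that brings most further target ("none" if no option brings more than 2 percentage points) (north-west / north-east / south / east / none)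
* target present, with what was taken out counted in, in percent of the starting material first charged, after north-east
* target present, with what was taken out counted in, in percent of the starting material first charged, after east

- In the summer flask the highest target reading is 46.8%, and by 40.0 h the starting material reading is 3.1%, well below target's 40.6%. My reckoning takes target's own concentration as the one that sets the order of the late fall: first order in target.
- The carried quantity is the loss half-life, the time in which target past its peak loses half of what stands at a first-order pace. Read from the last two summer readings, with their scatter, it is 48.8 h.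
- The last two dawn readings, taken at 85 °C from 60.0 h to 96.0 h, give 199 h, which is 4.08 times the summer value, though over a different span of the run.
- Carrying the summer reading of 40.6% forward to 3.0 d with 48.8 h gives 25.8%.
- The weak link is the constant half-life, which assumes a fall towards zero. A reversible fall levels off and its half-life stretches, so I commit to 25.8% as a low estimate of target in the summer flask, and leave open whether removal or heat can bring target back.
- The forecast, reckoned apart from this and with another constant, says 25%, none, 24% and 13%; its ground is “With nothing left to convert, heating only destroys target”.
- The flask gives 31.4% at 3.0 d, and the best option is north-west, with 16 percentage points further. North-east brings 12 points and reaches 43.5%, while east brings −2.4 points and ends at 29.0%.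

    starting material + second reagent → side product (k = 0.00730 L mol⁻¹ s⁻¹, Ea = 84.0 kJ mol⁻¹)
    second reagent + intermediate → target (k = 0.0510 L mol⁻¹ s⁻¹, Ea = 79.0 kJ mol⁻¹)
    target ⇌ isomer of the product (K = 1.50, k = 8.00 × 10⁻⁶ s⁻¹, Ea = 123 kJ mol⁻¹, ΔH = −52.0 kJ mol⁻¹)
    starting material + partner → intermediate (k = 0.00590 L mol⁻¹ s⁻¹, Ea = 90.0 kJ mol⁻¹)
    gas ⇌ second reagent, rate k5*(csat - [second reagent]) (kL = 3.10 × 10⁻⁵ s⁻¹)
    (constants at 100 °C)

- In the summer flask the loss half-life is 48.8 h over the last two readings and 86.3 h from the reading at 40.0 h to the value at 3.0 d, while the relaxation half-life of target and isomer of the product, by this step alone and both ways together, is 14.4 h, shorter than 3.0 d, and target stands at 31.4% beside 40.1% of the isomer, then at 28.6% after 720 h. In the dawn flask 199 h carries the reading at 60.0 h to 45.7% at 3.0 d, where that flask holds 45.5%.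

Readings and results were computed from invented constants, and the scatter is random.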